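# Proposed total synthesis of 6-hydroxykaempferol 3-O-sulfate (CNP0454531.0)

## Analysis of the target

The target is a flavonol, a 2-aryl-3-oxy-4H-chromen-4-one. Ring A is a benzene ring with hydroxyls on C5, C6 and C7 and hydrogen on C8. Ring C is the 4-pyranone (O1, C2, C3, C4, C4a, C8a), and ring B is a 4-hydroxyphenyl group on C2. O3 carries a sulfate monoester and there is no stereocentre, so the problem is one of regiochemistry and protecting-group logic. The sulfate on the enolic O3 is the most sensitive group: aqueous acid cleaves it, autocatalytically once it is in the free-acid form, and every sulfated intermediate is a salt, so it has to be introduced late. The 5,6,7-trihydroxylated ring A is a pyrogallol-type arene that air oxidises quickly in base, so it should be unmasked last under neutral, reducing conditions. The difficulty is to distinguish five oxygens so that only O3 is sulfated, and to place the carbonyl carbon on ring A beside three contiguous oxygens while C8 stays unsubstituted. The strategy rests on C4: it is a lone carbonyl carbon bonded only to C4a of ring A and to the oxygen-bearing C3. It can therefore be delivered as carbon monoxide between an aryl iodide (C4a–I) and the enolate carbon (C3) of an α-alkoxy ketone whose own carbonyl becomes C2. The oxygenation of ring A is also symmetric about the C6–O axis, so a symmetric 3,4,5-trioxygenated phenol can be desymmetrised by one ortho-iodination.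

## Retrosynthetic reasoning

**Target 19 back to sodium salt 17.** The last bonds cut are the four benzylic C–O bonds and the O–Na/O–H exchange. Hydrogenolysis is the only ether cleavage that spares a sulfate monoester, since protic or Lewis acids would remove the sulfate and base would expose the pyrogallol ring to oxidation. All four phenolic oxygens therefore travel as benzyl ethers, and the hydrogen sulfate 19 is released from its sodium salt 18 in the last operation.

**Sodium salt 17 back to flavonol 15.** The S–O3 bond is cut next. In 15 the only free hydroxyl is O3, so the regiochemistry of sulfation is decided by the protecting-group pattern and not by reagent selectivity. The forward reaction must sulfate a hydrogen-bonded, flanked enolic hydroxyl, and the first-formed pyridinium salt 16 must be exchanged to sodium salt 17 so that no amine reaches the hydrogenolysis catalyst.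

**Flavonol 15 back to diketone 12.** The O1–C2 bond of ring C is cut, together with the two acetal O–C bonds on O1 and O3. An ortho-hydroxyaryl 1,3-diketone closes to the 4-pyranone by addition and dehydration. With the same acid-labile methoxymethyl acetal on O1 and O3 and benzyl on the other four oxygens, one acid treatment should unmask both oxygens (13), close ring C (14) and leave O3 as the sole free hydroxyl of 15.

**Diketone 12 back to aryl iodide 6, carbon monoxide 11 and ketone 10.** Both C–C bonds of C4 are cut, C4a–C4 and C3–C4. C4 has no other carbon substituent, so it is a one-carbon linchpin, and removing it divides the skeleton into a ring A piece and a C3–C2–ring B piece of similar size. Cutting only C3–C4 would instead need a 2,6-dioxygenated benzoyl donor that is hindered and takes longer to make. The oxygen on C3 arrives on the enolate carbon of 10, so no later oxidation of C3 is required. The forward reaction has to join three components with acylation on carbon.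

**Aryl iodide 6 back to phenol 4 through iodophenol 5.** The C–I bond and the acetal on the future O1 are cut. The iodine must sit on the carbon flanked by the future O1 and the future C5–O. In the symmetric phenol 4 the two ortho carbons are equivalent and are the only open ring positions, so mono-iodination can give only 5. The free hydroxyl of 5 is by then the one oxygen that is not benzylated and is capped to give 6.

**Phenol 4 back to aldehyde 1 through 2 and 3.** The aryl C–O bond is traced to an aryl C–CHO bond. Peracid oxidation of the benzylated aldehyde 2 with aryl migration gives formate 3 and, after cleavage, phenol 4. Aldehyde 2 comes from the commercial trihydroxybenzaldehyde 1 by threefold benzylation. This supplies three identical ethers and one differentiated oxygen from a cheap gallic-type building block.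

**Ketone 10 back to the commercial ketone 7 through 8 and 9.** The acetal on the α-oxygen and the α-C–O bond are cut. Oxidation of the methyl ketone 7 through the masked hydroxy acetal 8 gives hydroxy ketone 9, which is capped to give 10.

## Alternatives that were turned down

**Alternative 1: Friedel–Crafts closure of a β-aryloxyacrylic acid.**
- Disconnection: C4–C4a. The precursor would be (E)-2-(allyloxy)-3-[4-(benzyloxy)phenyl]-3-[3,4,5-tris(benzyloxy)phenoxy]prop-2-enoic acid A2, in which phenol 4 is already attached through the future O1.
- Forward key step: trifluoroacetic anhydride activates A2 as a mixed anhydride, which acylates the ortho carbon of its own aryloxy ring and closes ring C. The product is 3-(allyloxy)-5,6,7-tris(benzyloxy)-2-[4-(benzyloxy)phenyl]-4H-chromen-4-one A1.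
- For it: the acylated ring is very electron-rich and its two ortho carbons are equivalent, so there is no regiochemical question. No halogenation, no metal and no gas are needed, and ring C and C4 are set in one intramolecular event. On the ring-forming step itself it is stronger than the chosen route.
- Against it: A2 is a tetrasubstituted alkene with oxygen on both carbons, and only the isomer with the carboxyl cis to the aryloxy group can cyclise. Reaching it with secure geometry needs either O-arylation of an α-alkoxy-β-keto ester enol or addition of 4 to an alkynoate followed by α-oxygenation, and neither is short. The strongly acidic medium meets four benzyl ethers on activated rings (trifluoroacetolysis, C-benzylation, C-trifluoroacetylation). The allyl group on O3 of A1 needs a separate removal before sulfation.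
- Comparison: the chosen route offers a convergent union of two fragments that are each two to four steps from catalogue compounds, and the O3 protecting group leaves in the same operation that closes ring C.

**Alternative 2: Carbene-catalysed benzoin closure of ring C.**
- Disconnection: C3–C4. The precursor would be the dialdehyde 2,3,4-tris(benzyloxy)-6-{1-[4-(benzyloxy)phenyl]-2-oxoethoxy}benzaldehyde A4.
- Forward key step: a triazolylidene carbene converts the aryl aldehyde into a Breslow intermediate that adds to the aliphatic aldehyde, closing ring C. The product is 5,6,7-tris(benzyloxy)-2-[4-(benzyloxy)phenyl]-3-hydroxychroman-4-one A3.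
- For it: it is metal-free and mild and uses no carbon monoxide, and on those points it is stronger. Like the chosen route it delivers O3 as the only free hydroxyl.
- Against it: the aryl aldehyde of A4 lies between two ortho oxygens on an electron-rich ring, so the carbene should engage the unhindered aliphatic aldehyde first and the acyl-anion polarity is then the wrong way round. The α-hydrogen of that aliphatic aldehyde is both benzylic and α-oxygenated and should enolise under the basic conditions that generate the carbene. A3 is at the dihydroflavonol oxidation level, so a C2–C3 dehydrogenation is still needed and two stereocentres are made only to be destroyed. A4 itself needs formylation of 4 and a hindered O-alkylation with an aldehyde equivalent.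
- Comparison: the chosen route reaches the flavonol oxidation level directly and replaces a labile aldehyde with the robust ketone 10.

**Alternative 3: Pyrone-masked polyketide chain folded into ring A.**
- Disconnection: C4a–C5, so ring A is built last. The precursor would be the pyranone keto ester methyl 2-(benzyloxy)-4-{6-[4-(benzyloxy)phenyl]-5-(methoxymethoxy)-4-oxo-4H-pyran-2-yl}-3-oxobutanoate A6.
- Forward key step: Mg(OMe)2 forms a polyanion whose dienolate carbon (the future C4a) attacks the ester carbonyl, and the new ring aromatises by enolisation. The product is 6-(benzyloxy)-2-[4-(benzyloxy)phenyl]-5,7-dihydroxy-3-(methoxymethoxy)-4H-chromen-4-one A5.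
- For it: no aromatic substitution on ring A is needed, the unsubstituted C8 follows from the chain, and O6 is differentiated from O5 and O7. As a de novo arene construction it is the more original plan, and it needs no aryl halide.
- Against it: A6 is a long, highly enolisable chain that would take more steps than the whole longest line of the chosen route. The polyanion has several nucleophilic sites and can also acylate on oxygen. The protecting-group pattern of A5 is the inverse of what the end game needs, with O3 masked and O5 and O7 free. Two further steps would be needed before sulfation, one of them benzylation of the chelated 5-hydroxyl, which reacts poorly.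
- Comparison: the chosen route buys ring A ready-made from aldehyde 1 and has the correct O3-versus-rest differentiation built in from the start.

Key step: step 7

Remark on the chemistry (assumption): the target is drawn as the free hydrogen sulfate. Aryl hydrogen sulfates hydrolyse autocatalytically, so the compound is carried as its sodium salt 18 and the free acid 19 is released only in the last operation with one equivalent of cold acid.

## Route

Step 1
Reactants: 1 3,4,5-trihydroxybenzaldehyde
Product: 2 3,4,5-tris(benzyloxy)benzaldehyde
Conditions: BnBr (3.6 equiv), K2CO3 (4.5 equiv), DMF, 60 °C, N2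
Reagents that add atoms: benzyl bromide, BrCc1ccccc1
Why: Williamson etherification of three phenoxides; the aldehyde is inert to carbonate and exclusion of air protects the pyrogallol unit until it is fully alkylated.

Step 2
Reactants: 2 3,4,5-tris(benzyloxy)benzaldehyde
Product: 4 3,4,5-tris(benzyloxy)phenol, via 3,4,5-tris(benzyloxy)phenyl formate 3 (not isolated)
Conditions: mCPBA (1.5 equiv), CH2Cl2, 0 °C to rt; then K2CO3 (cat.), MeOH, rt
Reagents that add atoms: 3-chloroperoxybenzoic acid (mCPBA), O=C(OO)c1cccc(Cl)c1
Why: Baeyer–Villiger oxidation of an electron-rich benzaldehyde with aryl migration (Dakin-type), then methanolysis of the labile aryl formate; a peracid is used because alkaline peroxide needs a free ortho or para hydroxyl, which 2 lacks.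

Step 3
Reactants: 4 3,4,5-tris(benzyloxy)phenol
Product: 5 3,4,5-tris(benzyloxy)-2-iodophenol
Conditions: NIS (1.0 equiv), MeCN, −20 to 0 °C, dark
Reagents that add atoms: N-iodosuccinimide, O=C1CCC(=O)N1I
Why: Electrophilic aromatic iodination at one of the two equivalent open positions, each ortho to the hydroxyl and para to a benzyloxy group; one equivalent at low temperature should stop at the mono-iodide because the first iodine deactivates and crowds the ring.

Step 4
Reactants: 5 3,4,5-tris(benzyloxy)-2-iodophenol
Product: 6 1,2,3-tris(benzyloxy)-4-iodo-5-(methoxymethoxy)benzene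
Conditions: MOMCl (1.5 equiv), iPr2NEt (2.5 equiv), CH2Cl2, 0 °C to rt
Reagents that add atoms: chloromethyl methyl ether, COCCl
Why: O-alkylation of the phenol with an α-chloro ether gives the acid-labile acetal on the oxygen that becomes O1, orthogonal to the three benzyl ethers.

Step 5
Reactants: 7 1-[4-(benzyloxy)phenyl]ethan-1-one
Product: 9 1-[4-(benzyloxy)phenyl]-2-hydroxyethan-1-one, via 2-[4-(benzyloxy)phenyl]-2,2-dimethoxyethan-1-ol 8 (not isolated)
Conditions: PhI(OAc)2 (1.1 equiv), KOH (5 equiv), MeOH, 0 °C to rt; then 2 M aq. HCl, THF, rt
Reagents that add atoms: methanol, CO (the two methoxy groups of 8 only); water, O (the carbonyl oxygen of 9)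
Why: Hypervalent-iodine α-hydroxylation of an aryl methyl ketone: the enolate is iodanylated, methoxide adds to the carbonyl, the alkoxide displaces iodobenzene to a methoxy epoxide and methoxide opens it to the hydroxy dimethyl acetal 8, whose hydroxyl oxygen is the former carbonyl oxygen; aqueous acid then hydrolyses the acetal to the α-hydroxy ketone.

Step 6
Reactants: 9 1-[4-(benzyloxy)phenyl]-2-hydroxyethan-1-one
Product: 10 1-[4-(benzyloxy)phenyl]-2-(methoxymethoxy)ethan-1-one
Conditions: MOMCl (1.5 equiv), iPr2NEt (2.5 equiv), CH2Cl2, 0 °C to rt
Reagents that add atoms: chloromethyl methyl ether, COCCl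
Why: O-alkylation of the primary alcohol with an α-chloro ether under amine base, which is too weak to enolise the ketone; the α-oxygen is thereby masked with the same acetal as O1.

Step 7
Reactants: 6 1,2,3-tris(benzyloxy)-4-iodo-5-(methoxymethoxy)benzene; 10 1-[4-(benzyloxy)phenyl]-2-(methoxymethoxy)ethan-1-one; 11 carbon monoxide
Product: 12 1-[4-(benzyloxy)phenyl]-2-(methoxymethoxy)-3-[2,3,4-tris(benzyloxy)-6-(methoxymethoxy)phenyl]propane-1,3-dione (racemic)
Conditions: 10 (2.0 equiv), NaN(SiMe3)2 (2.0 equiv), THF, 0 °C; then 6 (1.0 equiv), Pd(dba)2 (5 mol%), Xantphos (6 mol%), CO (1 atm), THF, 70 °C; aq. NH4Cl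
Reagents that add atoms: none
Why: Zerovalent palladium carrying Xantphos inserts into the C–I bond of 6, carbon monoxide 11 inserts into the aryl–palladium bond to give an aroyl complex of divalent palladium, the sodium enolate of 10 displaces iodide, and reductive elimination forms C3–C4 and returns zerovalent palladium. The closest known reaction type is the palladium-catalysed carbonylative α-arylation of aryl ketones with aryl iodides to 1,3-diketones. No ring is closed here, and the one new stereocentre (C2 of the dione, the future C3) forms racemic and uncontrolled, which does not matter because it becomes sp2 in step 8. Acylation has to beat direct α-arylation: the two ortho oxygen substituents of 6 slow aryl–enolate reductive elimination but favour the strain-relieving CO insertion, and CO at atmospheric pressure with the wide bite angle of Xantphos keeps palladium in the aroyl form. Acylation has to occur on carbon and not on the enolate oxygen: the second equivalent of enolate removes the product as its stabilised sodium 1,3-diketonate, and any enol ester formed is an acyl donor that the enolate converts to the same diketonate. Enolisation is unambiguous because 10 has a single enolisable carbon. The position of the new carbonyl on ring A is fixed by the iodine of 6, which lies between the acetal-protected oxygen (future O1) and a benzyloxy group (future C5–O).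

Step 8
Reactants: 12 1-[4-(benzyloxy)phenyl]-2-(methoxymethoxy)-3-[2,3,4-tris(benzyloxy)-6-(methoxymethoxy)phenyl]propane-1,3-dione
Product: 15 5,6,7-tris(benzyloxy)-2-[4-(benzyloxy)phenyl]-3-hydroxy-4H-chromen-4-one, via phenolic 2-hydroxy-1,3-diketone 13 (not isolated), via 2,3-dihydroxychromanone hemiketal 14 (not isolated)
Conditions: HCl (1.25 M in MeOH)–THF (2:1), 45 °C
Reagents that add atoms: none
Why: Acid-catalysed acetal exchange with methanol removes both methoxymethyl groups as dimethoxymethane, the freed phenol adds to the 4-(benzyloxy)benzoyl carbonyl (6-exo-trig) and the hemiketal 14 dehydrates to the conjugated 4-pyranone, the cyclodehydration that ends a Baker–Venkataraman flavone synthesis. Benzyl ethers are stable to dilute methanolic HCl at this temperature, and the order in which the two acetals leave does not matter because all paths converge on 15.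

Step 9
Reactants: 15 5,6,7-tris(benzyloxy)-2-[4-(benzyloxy)phenyl]-3-hydroxy-4H-chromen-4-one
Product: 17 sodium 5,6,7-tris(benzyloxy)-2-[4-(benzyloxy)phenyl]-4-oxo-4H-chromen-3-yl sulfate, via pyridinium sulfate salt 16 (not isolated)
Conditions: SO3·pyridine (6 equiv), pyridine, 55 °C; then aq. NaHCO3, reversed-phase chromatography
Reagents that add atoms: sulfur trioxide–pyridine complex, O=S(=O)([O-])[n+]1ccccc1; sodium hydrogencarbonate, [Na+].OC([O-])=O
Why: O-Sulfonation of the only free hydroxyl with a sulfur trioxide–amine complex; excess reagent and gentle heating answer the hydrogen bond to C4=O and the flanking 2-aryl group. The bicarbonate work-up exchanges pyridinium for sodium, so that no amine reaches the catalyst of step 10 and the sulfate stays a stable salt.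

Step 10
Reactants: 17 sodium 5,6,7-tris(benzyloxy)-2-[4-(benzyloxy)phenyl]-4-oxo-4H-chromen-3-yl sulfate
Product: 19 5,6,7-trihydroxy-2-(4-hydroxyphenyl)-4-oxo-4H-chromen-3-yl hydrogen sulfate, via sodium 6-hydroxykaempferol 3-sulfate 18 (not isolated)
Conditions: H2 (1 atm), Pd/C (10 wt%), MeOH–THF, rt; filter under Ar; then aq. HCl (1.0 equiv), 0 °C, cold C18 desalting
Reagents that add atoms: none
Why: Heterogeneous hydrogenolysis cleaves the four benzylic C–O bonds, while the sulfate monoester salt, the C4 carbonyl and the tetrasubstituted C2=C3 bond of the 4-pyranone should be inert at atmospheric pressure and room temperature. One equivalent of cold HCl then protonates the sulfate; 18 is the storage form.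

## Compound list

1 | 3,4,5-trihydroxybenzaldehyde | O=Cc1cc(O)c(O)c(O)c1 | starting material
2 | 3,4,5-tris(benzyloxy)benzaldehyde | O=Cc1cc(OCc2ccccc2)c(OCc2ccccc2)c(OCc2ccccc2)c1 | intermediate
3 | 3,4,5-tris(benzyloxy)phenyl formate | O=COc1cc(OCc2ccccc2)c(OCc2ccccc2)c(OCc2ccccc2)c1 | intermediate
4 | 3,4,5-tris(benzyloxy)phenol | Oc1cc(OCc2ccccc2)c(OCc2ccccc2)c(OCc2ccccc2)c1 | intermediate
5 | 3,4,5-tris(benzyloxy)-2-iodophenol | Oc1cc(OCc2ccccc2)c(OCc2ccccc2)c(OCc2ccccc2)c1I | intermediate
6 | 1,2,3-tris(benzyloxy)-4-iodo-5-(methoxymethoxy)benzene | COCOc1cc(OCc2ccccc2)c(OCc2ccccc2)c(OCc2ccccc2)c1I | intermediate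
7 | 1-[4-(benzyloxy)phenyl]ethan-1-one | CC(=O)c1ccc(OCc2ccccc2)cc1 | starting material
8 | 2-[4-(benzyloxy)phenyl]-2,2-dimethoxyethan-1-ol | COC(CO)(OC)c1ccc(OCc2ccccc2)cc1 | intermediate
9 | 1-[4-(benzyloxy)phenyl]-2-hydroxyethan-1-one | O=C(CO)c1ccc(OCc2ccccc2)cc1 | intermediate
10 | 1-[4-(benzyloxy)phenyl]-2-(methoxymethoxy)ethan-1-one | COCOCC(=O)c1ccc(OCc2ccccc2)cc1 | intermediate
11 | carbon monoxide | [C-]#[O+] | starting material
12 | 1-[4-(benzyloxy)phenyl]-2-(methoxymethoxy)-3-[2,3,4-tris(benzyloxy)-6-(methoxymethoxy)phenyl]propane-1,3-dione (racemic) | COCOc1cc(OCc2ccccc2)c(OCc2ccccc2)c(OCc2ccccc2)c1C(=O)C(OCOC)C(=O)c1ccc(OCc2ccccc2)cc1 | intermediate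
13 | 1-[4-(benzyloxy)phenyl]-2-hydroxy-3-[2,3,4-tris(benzyloxy)-6-hydroxyphenyl]propane-1,3-dione (racemic) | Oc1cc(OCc2ccccc2)c(OCc2ccccc2)c(OCc2ccccc2)c1C(=O)C(O)C(=O)c1ccc(OCc2ccccc2)cc1 | intermediate
14 | 5,6,7-tris(benzyloxy)-2-[4-(benzyloxy)phenyl]-2,3-dihydroxy-2,3-dihydro-4H-chromen-4-one (mixture of stereoisomers) | O=C1c2c(OCc3ccccc3)c(OCc3ccccc3)c(OCc3ccccc3)cc2OC(O)(c2ccc(OCc3ccccc3)cc2)C1O | intermediate
15 | 5,6,7-tris(benzyloxy)-2-[4-(benzyloxy)phenyl]-3-hydroxy-4H-chromen-4-one | O=c1c(O)c(-c2ccc(OCc3ccccc3)cc2)oc2cc(OCc3ccccc3)c(OCc3ccccc3)c(OCc3ccccc3)c12 | intermediate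
16 | pyridinium 5,6,7-tris(benzyloxy)-2-[4-(benzyloxy)phenyl]-4-oxo-4H-chromen-3-yl sulfate | c1cc[nH+]cc1.[O-]S(=O)(=O)Oc1c(-c2ccc(OCc3ccccc3)cc2)oc2cc(OCc3ccccc3)c(OCc3ccccc3)c(OCc3ccccc3)c2c1=O | intermediate
17 | sodium 5,6,7-tris(benzyloxy)-2-[4-(benzyloxy)phenyl]-4-oxo-4H-chromen-3-yl sulfate | [Na+].[O-]S(=O)(=O)Oc1c(-c2ccc(OCc3ccccc3)cc2)oc2cc(OCc3ccccc3)c(OCc3ccccc3)c(OCc3ccccc3)c2c1=O | intermediate
18 | sodium 5,6,7-trihydroxy-2-(4-hydroxyphenyl)-4-oxo-4H-chromen-3-yl sulfate | [Na+].[O-]S(=O)(=O)Oc1c(-c2ccc(O)cc2)oc2cc(O)c(O)c(O)c2c1=O | intermediate
19 | 5,6,7-trihydroxy-2-(4-hydroxyphenyl)-4-oxo-4H-chromen-3-yl hydrogen sulfate | O=c1c(OS(=O)(=O)O)c(-c2ccc(O)cc2)oc2cc(O)c(O)c(O)c12 | target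

## Step count and least certain steps

Total step count: 10. Longest linear sequence: 8 steps (steps 1 to 4, then 7 to 10); the ketone branch (steps 5 and 6) joins at step 7.

**Step 7 (key step).** The catalytic cycle may stall at the aroyl complex, because attack of the enolate is hindered by the two ortho oxygen substituents. The C–I bond may then be reduced, the enolate may be acylated on oxygen, or palladium may be lost as inactive carbonyl clusters. The fallback sets out from 6 and 10 and builds the same two bonds stepwise without carbon monoxide. Iodine–magnesium exchange on 6 (iPrMgCl·LiCl, THF, −20 °C) and formylation with DMF should give 2,3,4-tris(benzyloxy)-6-(methoxymethoxy)benzaldehyde F1. Aldol addition of the lithium enolate of 10 (LiN(SiMe3)2, THF, −78 °C) should give 1-[4-(benzyloxy)phenyl]-3-hydroxy-2-(methoxymethoxy)-3-[2,3,4-tris(benzyloxy)-6-(methoxymethoxy)phenyl]propan-1-one F2 as a diastereomer mixture. Dess–Martin oxidation of the secondary alcohol returns to the route at 12.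

**Step 8.** Methanol may cleave the non-enolised, 2-oxygenated 1,3-diketone by retro-Claisen fragmentation before the ring closes. Once the flavone has formed, the benzyl ether on C5, peri to the carbonyl, may be partly lost. The fallback sets out from 12 and separates the events, so that a free 2-hydroxy-1,3-diketone never forms. NaHSO4·SiO2 in CH2Cl2 at room temperature should remove only the phenolic acetal, and the freed phenol should cyclodehydrate to 5,6,7-tris(benzyloxy)-2-[4-(benzyloxy)phenyl]-3-(methoxymethoxy)-4H-chromen-4-one F3. The remaining enol acetal is then hydrolysed with CF3CO2H in wet CH2Cl2 at 0 °C, which returns to the route at 15.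

**Step 9.** Sulfation of the hydrogen-bonded, flanked 3-hydroxyl may be incomplete, and the sulfate monoester may hydrolyse during work-up and purification of the salt. The fallback sets out from 15 and introduces the sulfate as a neutral, chromatographable diester. 2,2,2-Trichloroethyl chlorosulfate with Et3N and DMAP in THF should give 5,6,7-tris(benzyloxy)-2-[4-(benzyloxy)phenyl]-4-oxo-4H-chromen-3-yl 2,2,2-trichloroethyl sulfate F4. Reductive fragmentation with Zn dust and ammonium formate in MeOH should give ammonium 5,6,7-tris(benzyloxy)-2-[4-(benzyloxy)phenyl]-4-oxo-4H-chromen-3-yl sulfate F5. Evaporation from aqueous NaHCO3 returns to the route at 17.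

**Step 10.** The sulfate may hydrolyse once the free acid is released, the unmasked pyrogallol-type ring A may oxidise in air, debenzylation may stop early through catalyst poisoning by sulfur-containing residues, and the C2=C3 bond may be over-reduced. The fallback sets out from 15 and avoids hydrogenation of a sulfate salt altogether. The diester F4 is made as described for step 9 and its benzyl ethers are cleaved with BCl3 and pentamethylbenzene in CH2Cl2 at −78 °C. This should give 5,6,7-trihydroxy-2-(4-hydroxyphenyl)-4-oxo-4H-chromen-3-yl 2,2,2-trichloroethyl sulfate F6. Zn dust and ammonium formate in MeOH under argon should then unmask the sulfate as ammonium 5,6,7-trihydroxy-2-(4-hydroxyphenyl)-4-oxo-4H-chromen-3-yl sulfate F7. One equivalent of cold HCl returns to the route at 19.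

**Step 5.** With an electron-rich aryl ketone, oxidative 1,2-aryl migration to an arylacetate and over-oxidation may compete with epoxide formation. The fallback sets out from 7 and uses halogenation and substitution. α-Bromination with PhNMe3·Br3 in THF should give 2-bromo-1-[4-(benzyloxy)phenyl]ethan-1-one F8. Sodium formate in aqueous ethanol at reflux should displace bromide to give 2-[4-(benzyloxy)phenyl]-2-oxoethyl formate F9, which hydrolyses in the same pot and returns to the route at 9.

**Step 3.** A second iodination at the other ortho carbon and oxidation of the very electron-rich phenol towards a quinone may erode the mono-iodide. The fallback sets out from 4 and replaces electrophilic substitution by directed metalation. Acetal protection (MOMCl, iPr2NEt) should give 1,2,3-tris(benzyloxy)-5-(methoxymethoxy)benzene F10. Lithiation with n-BuLi in THF at 0 °C should occur at the carbon between the acetal oxygen and a benzyloxy group, and an iodine quench returns to the route at 6.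

## Further compounds

F1 | step 7 | 2,3,4-tris(benzyloxy)-6-(methoxymethoxy)benzaldehyde | COCOc1cc(OCc2ccccc2)c(OCc2ccccc2)c(OCc2ccccc2)c1C=O
F2 | step 7 | 1-[4-(benzyloxy)phenyl]-3-hydroxy-2-(methoxymethoxy)-3-[2,3,4-tris(benzyloxy)-6-(methoxymethoxy)phenyl]propan-1-one (racemic diastereomer mixture) | COCOc1cc(OCc2ccccc2)c(OCc2ccccc2)c(OCc2ccccc2)c1C(O)C(OCOC)C(=O)c1ccc(OCc2ccccc2)cc1
F3 | step 8 | 5,6,7-tris(benzyloxy)-2-[4-(benzyloxy)phenyl]-3-(methoxymethoxy)-4H-chromen-4-one | COCOc1c(-c2ccc(OCc3ccccc3)cc2)oc2cc(OCc3ccccc3)c(OCc3ccccc3)c(OCc3ccccc3)c2c1=O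
F4 | step 9 | 5,6,7-tris(benzyloxy)-2-[4-(benzyloxy)phenyl]-4-oxo-4H-chromen-3-yl 2,2,2-trichloroethyl sulfate | O=c1c(OS(=O)(=O)OCC(Cl)(Cl)Cl)c(-c2ccc(OCc3ccccc3)cc2)oc2cc(OCc3ccccc3)c(OCc3ccccc3)c(OCc3ccccc3)c12
F5 | step 9 | ammonium 5,6,7-tris(benzyloxy)-2-[4-(benzyloxy)phenyl]-4-oxo-4H-chromen-3-yl sulfate | [NH4+].[O-]S(=O)(=O)Oc1c(-c2ccc(OCc3ccccc3)cc2)oc2cc(OCc3ccccc3)c(OCc3ccccc3)c(OCc3ccccc3)c2c1=O
F6 | step 10 | 5,6,7-trihydroxy-2-(4-hydroxyphenyl)-4-oxo-4H-chromen-3-yl 2,2,2-trichloroethyl sulfate | O=c1c(OS(=O)(=O)OCC(Cl)(Cl)Cl)c(-c2ccc(O)cc2)oc2cc(O)c(O)c(O)c12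
F7 | step 10 | ammonium 5,6,7-trihydroxy-2-(4-hydroxyphenyl)-4-oxo-4H-chromen-3-yl sulfate | [NH4+].[O-]S(=O)(=O)Oc1c(-c2ccc(O)cc2)oc2cc(O)c(O)c(O)c2c1=O
F8 | step 5 | 2-bromo-1-[4-(benzyloxy)phenyl]ethan-1-one | O=C(CBr)c1ccc(OCc2ccccc2)cc1
F9 | step 5 | 2-[4-(benzyloxy)phenyl]-2-oxoethyl formate | O=COCC(=O)c1ccc(OCc2ccccc2)cc1
F10 | step 3 | 1,2,3-tris(benzyloxy)-5-(methoxymethoxy)benzene | COCOc1cc(OCc2ccccc2)c(OCc2ccccc2)c(OCc2ccccc2)c1
A1 | alternative 1 | 3-(allyloxy)-5,6,7-tris(benzyloxy)-2-[4-(benzyloxy)phenyl]-4H-chromen-4-one | O=c1c(OCC=C)c(-c2ccc(OCc3ccccc3)cc2)oc2cc(OCc3ccccc3)c(OCc3ccccc3)c(OCc3ccccc3)c12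
A2 | alternative 1 | (E)-2-(allyloxy)-3-[4-(benzyloxy)phenyl]-3-[3,4,5-tris(benzyloxy)phenoxy]prop-2-enoic acid | OC(=O)/C(OCC=C)=C(\Oc1cc(OCc2ccccc2)c(OCc2ccccc2)c(OCc2ccccc2)c1)c1ccc(OCc2ccccc2)cc1
A3 | alternative 2 | 5,6,7-tris(benzyloxy)-2-[4-(benzyloxy)phenyl]-3-hydroxychroman-4-one (racemic stereoisomer mixture, one isomer drawn) | O=C1c2c(OCc3ccccc3)c(OCc3ccccc3)c(OCc3ccccc3)cc2O[C@H](c2ccc(OCc3ccccc3)cc2)[C@@H]1O
A4 | alternative 2 | 2,3,4-tris(benzyloxy)-6-{1-[4-(benzyloxy)phenyl]-2-oxoethoxy}benzaldehyde (racemic) | O=CC(Oc1cc(OCc2ccccc2)c(OCc2ccccc2)c(OCc2ccccc2)c1C=O)c1ccc(OCc2ccccc2)cc1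
A5 | alternative 3 | 6-(benzyloxy)-2-[4-(benzyloxy)phenyl]-5,7-dihydroxy-3-(methoxymethoxy)-4H-chromen-4-one | O=c1c(OCOC)c(-c2ccc(OCc3ccccc3)cc2)oc2cc(O)c(OCc3ccccc3)c(O)c12
A6 | alternative 3 | methyl 2-(benzyloxy)-4-{6-[4-(benzyloxy)phenyl]-5-(methoxymethoxy)-4-oxo-4H-pyran-2-yl}-3-oxobutanoate (racemic) | COC(=O)C(OCc1ccccc1)C(=O)Cc1cc(=O)c(OCOC)c(-c2ccc(OCc3ccccc3)cc2)o1
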